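Botryotin E is traced back to a tricyclic keto ketal in which rings A, B and D exist and ring C is still open. The feature exploited is the quaternary centre C8 on the trans-fused rings A/B. C13 stands axial, syn to the C10 methyl, and C14 equatorial, as expected from anti addition across a C8=C9 alkene. One Lewis acid treatment of an acyclic (3S,4S)-epoxy diene, whose C8 bears a 1-silyloxycyclopentyl group, should close rings A and B. By shift of C14 from C13 to C8 it should also enlarge the cyclopentane into the spiro cyclohexanone ring D. Aldol closure of ring C and adjustment of C9=C11, C13, C16 and C17 follow.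

Key step: step 10

Remarks on the chemistry
- Atom labels:
  - C1–C3 are the ring A CH2 groups. C4 bears the C19 methyl and the C18 CH2O group.
  - C5 and C10 are the A/B fusion carbons, and C20 is the methyl on C10. C6 and C7 are the ring B CH2 groups.
  - C8 is the quaternary centre and C9=C11 the alkene. C12 is the bridgehead CH and C13 the carbinol bridge.
  - C14–C15 form the CH2CH2 bridge. C16 is the tertiary carbinol and C17 its CH2OAc carbon.
  - Ring C is C8, C9, C11, C12, C13. Ring D is C8, C14, C15, C16, C12, C13.
- The ketone addition in step 5 creates C13 without control. Every compound from there to the cyclisation substrate is therefore a mixture of C13 epimers and is drawn with C13 undefined. C13 becomes the ketone carbon in step 10.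
- By the CIP rules the C8=C9 alkene of the substrate is Z, because C13 outranks C7. C7 and C11 are nevertheless trans along the chain, as in an E-polyprenyl unit.
- C18 carries TIPS and not an arylsilyl group, because step 19 uses lithium in ammonia.

Step 1
Reactants: 1 geranyl bromide; 2 1-(trimethylsilyl)propyne
Product: 5 (E)-6,10-dimethylundeca-5,9-dien-1-yne, via lithiated silylpropyne 3 (not isolated), via silylated dienyne 4 (not isolated)
Conditions: 2, nBuLi, THF, −78 to −20 °C; 1, −78 °C to rt; then MeOH, K2CO3 (cat.), rt
Reagents that add atoms: none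
Why: The propargylic lithium reagent displaces the primary allylic bromide by SN2 at its CH2 terminus (the silyl group blocks the alkyne end), which forms C6–C7 without touching the E alkene, and carbonate-catalysed methanolysis then removes the alkynyl silane (propargylation, protodesilylation).

Step 2
Reactants: 5 (E)-6,10-dimethylundeca-5,9-dien-1-yne
Product: 7 (E)-7,11-dimethyldodeca-6,10-dien-2-yn-1-ol, via lithium acetylide 6 (not isolated)
Conditions: nBuLi, THF, −78 °C; (CH2O)n, −78 °C to rt
Reagents that add atoms: paraformaldehyde (reacts as formaldehyde), C=O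
Why: Deprotonation of the terminal alkyne and addition of the acetylide to formaldehyde installs C11 as a propargylic alcohol (alkynylation of an aldehyde).

Step 3
Reactants: 7 (E)-7,11-dimethyldodeca-6,10-dien-2-yn-1-ol
Product: 9 (2Z,6E)-3-iodo-7,11-dimethyldodeca-2,6,10-trien-1-ol, via cyclic alkenylalanate 8 (not isolated)
Conditions: NaAlH2(OCH2CH2OMe)2, THF, 0 °C to rt; then I2, −78 to 0 °C
Reagents that add atoms: iodine, II
Why: Alkoxide-directed trans-hydroalumination puts aluminium on C8, cis to C11 in a five-membered alanate, and iodinolysis goes with retention, so that C7 and C11 end trans on the C8=C9 alkene (hydroalumination–iodination of a propargylic alcohol).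

Step 4
Reactants: 9 (2Z,6E)-3-iodo-7,11-dimethyldodeca-2,6,10-trien-1-ol
Product: 10 TBS ether of 9 (C11–OTBS, iodine on C8)
Conditions: TBSCl, imidazole, DMF, 0 °C to rt
Reagents that add atoms: tert-butyldimethylsilyl chloride, CC(C)(C)[Si](C)(C)Cl
Why: Standard silylation of a primary alcohol removes the acidic proton before the lithiation and gives a C11 group that can later be cleaved beside TIPS.

Step 5
Reactants: 10 TBS ether of 9; 11 1,4-dioxaspiro[4.4]nonan-7-one
Product: 13 7-[(2Z,6E)-1-(tert-butyldimethylsilyloxy)-7,11-dimethyldodeca-2,6,10-trien-3-yl]-1,4-dioxaspiro[4.4]nonan-7-ol (racemic at C13), via alkenyllithium 12 (not isolated)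
Conditions: 10, tBuLi (2 equiv), Et2O, −78 °C; added to 11·LaCl3·2LiCl, THF, −78 °C
Reagents that add atoms: none
Why: Iodine–lithium exchange keeps the alkene geometry, and the lanthanum salt activates the carbonyl and tempers the basicity, so that 1,2-addition (C8–C13 bond) should outrun enolisation and β-elimination of the β-keto ketal (addition of an alkenyllithium to a ketone).

Step 6
Reactants: 13 tertiary allylic alcohol
Product: 14 triethylsilyl ether of 13 (C13–OTES)
Conditions: TESOTf, 2,6-lutidine, CH2Cl2, −78 to 0 °C
Reagents that add atoms: triethylsilyl triflate, CC[Si](CC)(CC)OS(=O)(=O)C(F)(F)F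
Why: A silyl triflate with a hindered pyridine base silylates the tertiary alcohol at low temperature, where ketone-derived dioxolanes survive.

Step 7
Reactants: 14 triethylsilyl ether
Product: 15 (E)-allylic alcohol (C18–OH on the terminal C3=C4 alkene of 14)
Conditions: SeO2 (cat.), tBuOOH, CH2Cl2, 0 °C to rt, stopped at partial conversion, 14 recycled
Reagents that add atoms: selenium dioxide (oxygen carrier), O=[Se]=O; tert-butyl hydroperoxide (terminal oxidant), CC(C)(C)OO
Why: Riley allylic oxidation (ene reaction, then [2,3]-shift) should pick the terminal isopropylidene group, the most electron-rich and least hindered alkene (C8=C9 is deactivated by two allylic C–O bonds), and it oxidises the E methyl group.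

Step 8
Reactants: 15 (E)-allylic alcohol
Product: 16 (3S,4S)-epoxy alcohol
Conditions: Ti(OiPr)4 (cat.), L-(+)-diethyl tartrate (cat.), tBuOOH, 4 Å MS, CH2Cl2, −20 °C
Reagents that add atoms: tert-butyl hydroperoxide, CC(C)(C)OO
Why: In the Sharpless asymmetric epoxidation only the alkene of the titanium-bound allylic alcohol reacts, and the L-(+)-tartrate sends oxygen to the face that gives the (3S,4S)-epoxide, the source of all absolute configuration.

Step 9
Reactants: 16 (3S,4S)-epoxy alcohol
Product: 17 cyclisation substrate: (3S,4S)-epoxy diene with C18–OTIPS, C11–OTBS, C13–OTES and the C16 ketal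
Conditions: TIPSCl, imidazole, DMAP (cat.), DMF, rt
Reagents that add atoms: triisopropylsilyl chloride, CC(C)[Si](Cl)(C(C)C)C(C)C
Why: Silylation under neutral to basic conditions leaves the epoxide alone, and the bulky silyl group keeps the C18 oxygen from chelating the Lewis acid in the next step.

Step 10
Reactants: 17 cyclisation substrate
Product: 18 tricyclic 3β-hydroxy decalin with spiro cyclohexanone ring D (C13 ketone, C16 ketal, C11–OTBS on C9, C18–OTIPS)
Conditions: MeAlCl2 (3 equiv), CH2Cl2 (high dilution), −78 °C; Et3N, then aq. MeOH at −78 °C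
Reagents that add atoms: none
Why: Proposed new method: MeAlCl2 binds the epoxide oxygen, C4–O breaks under backside attack by C5, the C10 cation is taken by C9, and the C8 cation that develops next to the silyloxy carbon C13 is discharged by a 1,2-shift of C14, after which the oxocarbenium ion gives its Et3Si group to chloride and leaves the C13 ketone. The closest known reactions are the epoxide-initiated cation–olefin polycyclisation and the Prins–pinacol type ring enlargement of 1-alkenylcycloalkyl silyl ethers, which are merged here in one cascade. Ring A closes 6-endo at both the epoxide and the C5=C10 alkene, ring B closes 6-endo-trig at the C8=C9 alkene, both through chair folds, and ring D arises by five-to-six ring expansion. C3 keeps the Sharpless configuration and becomes the equatorial 3β-alcohol, C4 is inverted so that the E-placed CH2OTIPS ends equatorial, C5 and C10 become trans because the C5=C10 alkene is E, C9 holds C11 equatorial because C7 and C11 are trans on the C8=C9 alkene, and C8 receives C14 anti to the new C9–C10 bond, hence equatorial, with C13 axial and syn to the C10 methyl. The step needs migration of C14 and not of C12, which the C16 ketal should secure by draining electron density from its neighbour C12 (the more so once aluminium sits on a ketal oxygen), so that both C13 epimers converge on 18. It also needs the epoxide to ionise before the ketal or the tertiary allylic silyl ether, for which the low temperature, the proton-scavenging Al–Me bond and the same electron-withdrawing ketal speak.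

Step 11
Reactants: 18 tricyclic 3β-alcohol
Product: 19 C3 O-phenyl thionocarbonate of 18
Conditions: PhOC(S)Cl, DMAP, CH2Cl2, rt
Reagents that add atoms: O-phenyl chlorothionoformate, ClC(=S)Oc1ccccc1
Why: DMAP-catalysed acylation of the only free hydroxyl at room temperature is mild enough for the β-keto ketal and prepares the Barton–McCombie deoxygenation.

Step 12
Reactants: 19 C3 thionocarbonate
Product: 20 3-deoxy tricycle (C13 ketone, C16 ketal, C11–OTBS, C18–OTIPS)
Conditions: Bu3SnH, AIBN (cat.), toluene, 90 °C
Reagents that add atoms: none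
Why: In the Barton–McCombie reaction the stannyl radical adds to C=S, the secondary C3 radical is released and takes hydrogen from the stannane, and no other group in the molecule reacts with these radicals.

Step 13
Reactants: 20 3-deoxy tricycle
Product: 21 C11 primary alcohol (may rest in part as the hemiketal with C13)
Conditions: HF·pyridine, pyridine, THF, 0 °C
Reagents that add atoms: none
Why: Buffered HF cleaves the primary TBS ether much faster than the bulkier neopentyl TIPS ether, and the excess pyridine protects the ketal (selective desilylation).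

Step 14
Reactants: 21 C11 primary alcohol
Product: 22 keto aldehyde (C11 aldehyde on C9, C13 ketone)
Conditions: nPr4N[RuO4] (cat.), NMO, 4 Å MS, CH2Cl2, rt
Reagents that add atoms: none
Why: The Ley–Griffith oxidation stops at the aldehyde under neutral, water-free conditions that spare the β-keto ketal and the C9 stereocentre.

Step 15
Reactants: 22 keto aldehyde
Product: 24 tetracyclic ketol (bicyclo[3.2.1]octane rings C/D; C11 carbinol configuration left open, either epimer is carried on), via lithium enolate 23 (not isolated)
Conditions: LiN(SiMe3)2, THF, −78 °C; AcOH, −78 °C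
Reagents that add atoms: none
Why: C12 is the only enolisable position of the C13 ketone, and at −78 °C its lithium enolate should add to the neighbouring C11 aldehyde faster than it expels a ketal oxygen, with C12 fixed by the bridge because C11 can only reach the ring D face on which C9 stands (intramolecular aldol addition to a bridged ketol).

Step 16
Reactants: 24 tetracyclic ketol
Product: 25 11,13-diketone
Conditions: Dess–Martin periodinane, CH2Cl2, 0 °C to rt
Reagents that add atoms: none
Why: The Dess–Martin oxidation takes either C11 epimer to the same diketone without base and hence without retro-aldol cleavage, which makes the route independent of a stereochemically matched dehydration (Bredt's rule bars loss of H12, and H9 need not be aligned with the C11 oxygen).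

Step 17
Reactants: 25 11,13-diketone
Product: 27 C9=C11 enol triflate, via potassium enolate 26 (not isolated)
Conditions: KN(SiMe3)2, THF, −78 to −20 °C; PhNTf2, −78 °C to rt
Reagents that add atoms: N-phenylbis(trifluoromethanesulfonimide), O=S(=O)(N(c1ccccc1)S(=O)(=O)C(F)(F)F)C(F)(F)F
Why: H9 is the only hydrogen that can be removed (C8 is quaternary, H12 is a bridgehead hydrogen), so that the enolate and its triflate form with the double bond at C9=C11 only (regiospecific enol triflate formation).

Step 18
Reactants: 27 enol triflate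
Product: 28 9(11)-ene 13-ketone (C16 ketal, C18–OTIPS)
Conditions: Pd(OAc)2 (cat.), PPh3, HCO2H, Et3N, DMF, 60 °C
Reagents that add atoms: none
Why: Oxidative addition of the vinyl C–O bond to zerovalent palladium, exchange for formate, loss of CO2 and reductive elimination replace the triflate by hydrogen with the alkene in place (palladium-catalysed formate reduction of an enol triflate).

Step 19
Reactants: 28 9(11)-ene 13-ketone
Product: 29 13-alcohol (OH equatorial on ring D, syn to C9=C11)
Conditions: Li, NH3(l)/THF, EtOH, −78 °C
Reagents that add atoms: none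
Why: Dissolving-metal reduction of the non-enolisable bridge ketone runs through the ketyl and its carbanion, which should settle with the solvated oxygen in the roomier position, equatorial on ring D and free of 1,3-diaxial contact with the axial ketal oxygen and H14, whereas complex hydrides such as LiAlH4 would enter from the open alkene side and give the C13 epimer.

Step 20
Reactants: 29 13-alcohol
Product: 30 C13–OTBS ether
Conditions: TBSOTf, 2,6-lutidine, CH2Cl2, 0 °C
Reagents that add atoms: tert-butyldimethylsilyl triflate, CC(C)(C)[Si](C)(C)OS(=O)(=O)C(F)(F)F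
Why: Silylation blocks the C13 alkoxide, which would otherwise allow retro-aldol cleavage of the well-aligned C12–C13 bond once C16 is a ketone under basic conditions.

Step 21
Reactants: 30 C13–OTBS ether
Product: 31 C16 ketone
Conditions: PPTS (cat.), acetone/H2O, 55 °C
Reagents that add atoms: water, O
Why: Mild acid hydrolysis removes the dioxolane while the hindered secondary TBS and the TIPS ether persist, and the β-silyloxy ketone cannot eliminate because C12 is a bridgehead (ketal hydrolysis).

Step 22
Reactants: 31 C16 ketone
Product: 32 C16 exocyclic methylene compound (C16=C17)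
Conditions: Ph3PCH3Br, KOtBu, THF, 0 °C to rt
Reagents that add atoms: methyltriphenylphosphonium bromide, C[P+](c1ccccc1)(c1ccccc1)c1ccccc1.[Br-]
Why: The Wittig methylenation meets a single carbonyl group here, so that no choice between C13 and C16 is needed, and it brings in C17.

Step 23
Reactants: 32 C16 methylene compound
Product: 33 16,17-diol (C16–OH equatorial, C17 axial on ring D)
Conditions: OsO4 (cat.), NMO, acetone/H2O, 0 °C to rt
Reagents that add atoms: osmium tetroxide, O=[Os](=O)(=O)=O; N-methylmorpholine N-oxide, C[N+]1([O-])CCOCC1; water, O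
Why: In the Upjohn dihydroxylation OsO4 should approach the methylenecyclohexane from its equatorial (endo) face, away from the axial hydrogens on C13 and C14, which sets C16, while the C9=C11 alkene is screened by the C13 silyl ether, the C10 methyl and ring D.

Step 24
Reactants: 33 16,17-diol
Product: 34 C17 monoacetate
Conditions: Ac2O (1.1 equiv), pyridine, 0 °C
Reagents that add atoms: acetic anhydride, CC(=O)OC(C)=O
Why: The primary C17 hydroxyl is acylated far faster than the tertiary C16 hydroxyl, and all other oxygens are silylated (selective acetylation).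

Step 25
Reactants: 34 C17 monoacetate
Product: 35 botryotin E
Conditions: HF·pyridine, THF, 0 °C to rt
Reagents that add atoms: none
Why: Acidic fluoride removes the C13 TBS and the C18 TIPS group in one operation without hydrolysis or migration of the acetate (global desilylation).

Compound list
1 | geranyl bromide | CC(C)=CCC/C(C)=C/CBr | starting material
2 | 1-(trimethylsilyl)propyne | CC#C[Si](C)(C)C | starting material
3 | 3-lithio-1-(trimethylsilyl)propyne | [Li]CC#C[Si](C)(C)C | intermediate
4 | (E)-(6,10-dimethylundeca-5,9-dien-1-yn-1-yl)trimethylsilane | CC(C)=CCC/C(C)=C/CCC#C[Si](C)(C)C | intermediate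
5 | (E)-6,10-dimethylundeca-5,9-dien-1-yne | CC(C)=CCC/C(C)=C/CCC#C | intermediate
6 | lithium acetylide of 5 | CC(C)=CCC/C(C)=C/CCC#C[Li] | intermediate
7 | (E)-7,11-dimethyldodeca-6,10-dien-2-yn-1-ol | CC(C)=CCC/C(C)=C/CCC#CCO | intermediate
8 | sodium cyclic alkenylalanate (Al on C8, bound to the C11 oxygen) | [Na+].COCCO[Al-]1(OCCOC)OCC=C1CC/C=C(\C)CCC=C(C)C | intermediate
9 | (2Z,6E)-3-iodo-7,11-dimethyldodeca-2,6,10-trien-1-ol | CC(C)=CCC/C(C)=C/CC/C(I)=C/CO | intermediate
10 | TBS ether of 9 | CC(C)=CCC/C(C)=C/CC/C(I)=C/CO[Si](C)(C)C(C)(C)C | intermediate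
11 | 1,4-dioxaspiro[4.4]nonan-7-one | O=C1CCC2(C1)OCCO2 | starting material
12 | alkenyllithium from 10 (Li on C8) | CC(C)=CCC/C(C)=C/CC/C([Li])=C/CO[Si](C)(C)C(C)(C)C | intermediate
13 | tertiary allylic alcohol (C13–OH, racemic) | CC(C)=CCC/C(C)=C/CC/C(=C/CO[Si](C)(C)C(C)(C)C)C1(O)CCC2(C1)OCCO2 | intermediate
14 | C13 triethylsilyl ether | CC(C)=CCC/C(C)=C/CC/C(=C/CO[Si](C)(C)C(C)(C)C)C1(O[Si](CC)(CC)CC)CCC2(C1)OCCO2 | intermediate
15 | (E)-C18 allylic alcohol | OC/C(C)=C/CC/C(C)=C/CC/C(=C/CO[Si](C)(C)C(C)(C)C)C1(O[Si](CC)(CC)CC)CCC2(C1)OCCO2 | intermediate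
16 | (3S,4S)-epoxy alcohol (C13 epimers) | OC[C@]1(C)O[C@H]1CC/C(C)=C/CC/C(=C/CO[Si](C)(C)C(C)(C)C)C2(O[Si](CC)(CC)CC)CCC3(C2)OCCO3 | intermediate
17 | cyclisation substrate, (3S,4S)-epoxy diene 1-alkenylcyclopentyl triethylsilyl ether (C13 epimers) | CC(C)[Si](C(C)C)(C(C)C)OC[C@]1(C)O[C@H]1CC/C(C)=C/CC/C(=C/CO[Si](C)(C)C(C)(C)C)C2(O[Si](CC)(CC)CC)CCC3(C2)OCCO3 | intermediate
18 | tricyclic 3β-hydroxy decalin with spiro cyclohexanone ring D | O=C1CC2(OCCO2)CC[C@@]13CC[C@H]4[C@](C)(CO[Si](C(C)C)(C(C)C)C(C)C)[C@@H](O)CC[C@]4(C)[C@H]3CO[Si](C)(C)C(C)(C)C | intermediate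
19 | C3 O-phenyl thionocarbonate | O=C1CC2(OCCO2)CC[C@@]13CC[C@H]4[C@](C)(CO[Si](C(C)C)(C(C)C)C(C)C)[C@@H](OC(=S)Oc5ccccc5)CC[C@]4(C)[C@H]3CO[Si](C)(C)C(C)(C)C | intermediate
20 | 3-deoxy tricycle | O=C1CC2(OCCO2)CC[C@@]13CC[C@H]4[C@](C)(CO[Si](C(C)C)(C(C)C)C(C)C)CCC[C@]4(C)[C@H]3CO[Si](C)(C)C(C)(C)C | intermediate
21 | C11 primary alcohol | O=C1CC2(OCCO2)CC[C@@]13CC[C@H]4[C@](C)(CO[Si](C(C)C)(C(C)C)C(C)C)CCC[C@]4(C)[C@H]3CO | intermediate
22 | keto aldehyde | O=C1CC2(OCCO2)CC[C@@]13CC[C@H]4[C@](C)(CO[Si](C(C)C)(C(C)C)C(C)C)CCC[C@]4(C)[C@H]3C=O | intermediate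
23 | lithium C12=C13 enolate of 22 | [Li]OC1=CC2(OCCO2)CC[C@@]13CC[C@H]4[C@](C)(CO[Si](C(C)C)(C(C)C)C(C)C)CCC[C@]4(C)[C@H]3C=O | intermediate
24 | tetracyclic ketol (C11 undefined) | O=C1[C@@]23CC[C@H]4[C@](C)(CO[Si](C(C)C)(C(C)C)C(C)C)CCC[C@]4(C)[C@H]2C(O)[C@@H]1C5(OCCO5)CC3 | intermediate
25 | 11,13-diketone | O=C1[C@@]23CC[C@H]4[C@](C)(CO[Si](C(C)C)(C(C)C)C(C)C)CCC[C@]4(C)[C@H]2C(=O)[C@@H]1C5(OCCO5)CC3 | intermediate
26 | potassium C9=C11 enolate of 25 | O=C1[C@@]23CC[C@H]4[C@](C)(CO[Si](C(C)C)(C(C)C)C(C)C)CCC[C@]4(C)C2=C(O[K])[C@@H]1C5(OCCO5)CC3 | intermediate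
27 | C9=C11 enol triflate | O=C1[C@@]23CC[C@H]4[C@](C)(CO[Si](C(C)C)(C(C)C)C(C)C)CCC[C@]4(C)C2=C(OS(=O)(=O)C(F)(F)F)[C@@H]1C5(OCCO5)CC3 | intermediate
28 | 9(11)-ene 13-ketone | O=C1[C@@]23CC[C@H]4[C@](C)(CO[Si](C(C)C)(C(C)C)C(C)C)CCC[C@]4(C)C2=C[C@@H]1C5(OCCO5)CC3 | intermediate
29 | 13-alcohol | O[C@H]1[C@@]23CC[C@H]4[C@](C)(CO[Si](C(C)C)(C(C)C)C(C)C)CCC[C@]4(C)C2=C[C@@H]1C5(OCCO5)CC3 | intermediate
30 | C13–OTBS ether | CC(C)(C)[Si](C)(C)O[C@H]1[C@@]23CC[C@H]4[C@](C)(CO[Si](C(C)C)(C(C)C)C(C)C)CCC[C@]4(C)C2=C[C@@H]1C5(OCCO5)CC3 | intermediate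
31 | C16 ketone | CC(C)(C)[Si](C)(C)O[C@H]1[C@@]23CC[C@H]4[C@](C)(CO[Si](C(C)C)(C(C)C)C(C)C)CCC[C@]4(C)C2=C[C@@H]1C(=O)CC3 | intermediate
32 | C16 methylene compound | CC(C)(C)[Si](C)(C)O[C@H]1[C@@]23CC[C@H]4[C@](C)(CO[Si](C(C)C)(C(C)C)C(C)C)CCC[C@]4(C)C2=C[C@@H]1C(=C)CC3 | intermediate
33 | 16,17-diol | CC(C)(C)[Si](C)(C)O[C@H]1[C@@]23CC[C@H]4[C@](C)(CO[Si](C(C)C)(C(C)C)C(C)C)CCC[C@]4(C)C2=C[C@@H]1[C@@](O)(CO)CC3 | intermediate
34 | C17 monoacetate | CC(C)(C)[Si](C)(C)O[C@H]1[C@@]23CC[C@H]4[C@](C)(CO[Si](C(C)C)(C(C)C)C(C)C)CCC[C@]4(C)C2=C[C@@H]1[C@@](O)(COC(C)=O)CC3 | intermediate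
35 | botryotin E | CC(=O)OC[C@@]1(O)CC[C@]23CC[C@H]4[C@](C)(CO)CCC[C@]4(C)C2=C[C@H]1[C@H]3O | target

Total step count: 25. Longest linear sequence: 25 steps (from 1 and 2).

Steps most likely to fail

1. Step 10.
   - What may go wrong: the cascade may stop early by proton loss from the C10 or C8 cation. The activated epoxide may rearrange by hydride shift to a C3 ketone. The ketal or the tertiary allylic silyl ether may ionise. C12 may migrate in competition with C14.
   - Fallback (known chemistry, from 17 back to 18): the three bonds are made in two separate operations. Cp2TiCl, made from Cp2TiCl2 and Mn dust in THF, opens the epoxide of 17 homolytically (trivalent titanium, C4 radical). Two 6-endo radical closures then build rings A and B, and the tertiary C8 radical ends by loss of a C7 hydrogen. This gives the bicyclic 7-ene F1 with the silyloxycyclopentane intact (epoxypolyene radical cyclisation; the larger CH2OTIPS group should again take the equatorial place on C4). Tf2NH in CH2Cl2 at −78 °C then protonates C7 of the bicyclic 7-ene F1. The open tertiary C8 cation has its β face covered by the C10 methyl, so C14 should enter from the α face, as in an equatorial attack on a cyclohexanone with a 3-axial substituent. Loss of the silyl group gives 18 (acid-induced semipinacol ring enlargement of a 1-alkenylcycloalkyl silyl ether).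

2. Step 15.
   - What may go wrong: the C12 enolate may expel the axial ketal oxygen (E1cB opening of the dioxolane to a vinylogous ester). Closure may be slow because the enolate double bond lies inside the ring being formed. The aldolate may revert on warming.
   - Fallback (from 21 to 25): ring C is closed by acylation in place of aldol addition. TEMPO/PhI(OAc)2 in aqueous MeCN takes 21 to the carboxylic acid F2, and C6F5OC(O)CF3/pyridine gives the pentafluorophenyl ester F3. Soft enolisation with MgBr2·OEt2 and iPr2NEt in CH2Cl2 should then bring about C-acylation at C12 without a free enolate. This leads directly to diketone 25 and makes 22 to 24 unnecessary.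

3. Step 19.
   - What may go wrong: protonation of the carbanion from the alkene side, or chelation of lithium between O13 and the axial ketal oxygen, would erode the facial selectivity at C13.
   - Fallback (from 28 to 35): the ketone is kept until C17 is in place, and hydride is then delivered from within.
     - Hydrolysis of 28 (PPTS, aqueous acetone) gives the 13,16-dione F4.
     - One equivalent of Ph3P=CH2 should pick the C16 carbonyl, since C13 lies between the quaternary C8 and the bridgehead C12, and give the methylene ketone F5.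
     - OsO4/NMO gives the keto diol F6. The facial course at C16 has to be checked here, because C13 is trigonal and the exo face is more open.
     - Me4NBH(OAc)3 in MeCN/AcOH binds to the axial C17 hydroxyl, which sits over the ring D face of the C13 carbonyl, and passes hydride to that face to give the triol F7 (hydroxyl-directed reduction).
     - Ac2O/pyridine acetylates the primary alcohol to the monoacetate F8, and HF·pyridine frees C18 to give 35.

Further compounds
F1 | step 10 | bicyclic 7-ene (3β-OH, C18–OTIPS, C11–OTBS, C8 bearing the 1-triethylsilyloxycyclopentane ketal) | CC[Si](CC)(CC)OC1(CCC2(C1)OCCO2)C3=CC[C@H]4[C@](C)(CO[Si](C(C)C)(C(C)C)C(C)C)[C@@H](O)CC[C@]4(C)[C@H]3CO[Si](C)(C)C(C)(C)C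
F2 | step 15 | C11 carboxylic acid | O=C1CC2(OCCO2)CC[C@@]13CC[C@H]4[C@](C)(CO[Si](C(C)C)(C(C)C)C(C)C)CCC[C@]4(C)[C@H]3C(=O)O
F3 | step 15 | C11 pentafluorophenyl ester | O=C1CC2(OCCO2)CC[C@@]13CC[C@H]4[C@](C)(CO[Si](C(C)C)(C(C)C)C(C)C)CCC[C@]4(C)[C@H]3C(=O)Oc5c(F)c(F)c(F)c(F)c5F
F4 | step 19 | 13,16-dione | O=C1[C@@]23CC[C@H]4[C@](C)(CO[Si](C(C)C)(C(C)C)C(C)C)CCC[C@]4(C)C2=C[C@@H]1C(=O)CC3
F5 | step 19 | C16 methylene 13-ketone | O=C1[C@@]23CC[C@H]4[C@](C)(CO[Si](C(C)C)(C(C)C)C(C)C)CCC[C@]4(C)C2=C[C@@H]1C(=C)CC3
F6 | step 19 | 13-keto 16,17-diol | O=C1[C@@]23CC[C@H]4[C@](C)(CO[Si](C(C)C)(C(C)C)C(C)C)CCC[C@]4(C)C2=C[C@@H]1[C@@](O)(CO)CC3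
F7 | step 19 | 13,16,17-triol | O[C@H]1[C@@]23CC[C@H]4[C@](C)(CO[Si](C(C)C)(C(C)C)C(C)C)CCC[C@]4(C)C2=C[C@@H]1[C@@](O)(CO)CC3
F8 | step 19 | C17 monoacetate with C18–OTIPS | O[C@H]1[C@@]23CC[C@H]4[C@](C)(CO[Si](C(C)C)(C(C)C)C(C)C)CCC[C@]4(C)C2=C[C@@H]1[C@@](O)(COC(C)=O)CC3
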